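As the chemist on this flask I had two exits for free monomer to weigh: chains, and the protic impurity, which leaves it as quenched substrate.

common to all: initiator 1.7 mM
- larch: free monomer 17 mM; transfer agent 0.71 mM; protic impurity 8.5 mM; capture agent 0.85 mM; run made earlier
- elm: free monomer 17 mM; transfer agent 1.1 mM; protic impurity 8.5 mM; capture agent 0.85 mM; run made earlier
- ash: free monomer 26 mM; transfer agent 0.51 mM; protic impurity 8.5 mM; capture agent 0.85 mM; run made earlier
- flask: free monomer 17 mM; transfer agent 0.510 mM; protic impurity 8.50 mM; capture agent 0.850 mM; time 2.0 h

- larch (time / min: monomer in chains / %, free monomer / %, quenched substrate / %): 6.00: 16, 72, 10; 20.0: 37, 37, 16; 30.0: 42, 27, 23; 50.0: 52, 19, 28; 80.0: 57, 10, 30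
- elm (time / min: monomer in chains / %, free monomer / %, quenched substrate / %): 6.00: 18, 69, 10; 10.0: 22, 60, 12; 20.0: 34, 41, 20; 40.0: 49, 21, 26; 80.0: 59, 9, 32
- ash (time / min: monomer in chains / %, free monomer / %, quenched substrate / %): 15.0: 30, 47, 17; 30.0: 42, 28, 21; 40.0: 46, 24, 22; 60.0: 54, 15, 26; 80.0: 58, 10, 25

(each reading ± 1.5 percentage points)

- percentages count the free monomer that a species holds: one idle adduct counts as two
- monomer in chains is meant together with its idle adduct
- in an amount of monomer in chains, one idle adduct counts as one monomer in chains

* the monomer in chains in the flask at 2.0 h, as a percentage of the free monomer charged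
* the free monomer in the flask at 2.0 h, as a percentage of the free monomer charged
* the quenched substrate in the flask at 2.0 h, as a percentage of the free monomer charged
* the idle adduct in the flask at 2.0 h, as a percentage of the free monomer charged

Both exits consume free monomer, so I assumed it cancels from the ratio of their rates, with quenching proportional to x, the fraction of impurity charge left. Chains, in multiples of the initiator charge, should then grow in proportion to minus ln x, provided that whatever carries chain growth holds its strength, which I also assumed. The last readings gave that proportion as 6.22 in larch, 5.77 in elm and 6.13 in ash. I took their mean, 6.04, as the reach: chains per initiator charged, per unit of minus ln x.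

I took larch at 80.0 min as my starting point, because of the earlier runs it stands nearest the flask in transfer agent at the same free monomer charge: 0.71 mM against the flask's 0.510 mM, while elm had 1.1 mM. There x read 0.400, so I reckoned the share of departing monomer going to chains at 0.751 (the selectivity factor in share form). As x falls, that share drifts up, to 0.335 in x and 0.783 in share if everything uncommitted leaves. Uncommitted monomer in larch, counted in neither chains nor quenched substrate, read 13.0 %, down from 20.0 % at 50.0 min, and I let larch stand in for the flask from here on. My upper bound let it all leave by 2.0 h, giving chains 67.2 %. For my lower bound I supposed it kept 0.5 of the logarithmic rate of fall between those two readings, leaving 9.75 % and chains 59.4 %. The full rate gave 61.3 %, my own figure.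

The forecast, holding that “The monomer lost splits about 2:1 between chains and quenched substrate”, gave chains 60.5 % (57 % to 64 %), free monomer 6.5 %, quenched substrate 31 % and idle adduct 2.5 %. Its chains lay inside my bracket, a little below my figure.

    free monomer + initiator → living end + monomer in chains (k = 0.370 M⁻¹ s⁻¹)
    free monomer + living end → monomer in chains + living end, rate k2*[living end]*[free monomer] (k = 0.250 M⁻¹ s⁻¹)
    living end + transfer agent → dead chain (kL = 0.0270 M⁻¹ s⁻¹)
    protic impurity + free monomer → quenched substrate (k = 0.0380 M⁻¹ s⁻¹)
    free monomer + monomer in chains ⇌ idle adduct, settled at all times (K = 46.0 M⁻¹)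
    living end + capture agent → trapped intermediate (k = 0.0620 M⁻¹ s⁻¹)

The flask gave chains 62.8 %, inside the bracket, with free monomer 3.85 %, quenched substrate 31.5 % and idle adduct 3.67 %. The living end went from 92.8 % of the initiator charge at 0.200 h to 70.1 % at 2.00 h. With 37 % of the impurity left, the flask's own reach came to 6.32. The neighbour charged with 21 mM of protic impurity kept 54 % of it, so my reach predicted chains of 37.7 %, and that flask gave 41.9 %.

(All runs stem from a simulated flask from invented constants; noise was put on by code.)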